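The plan rests on cutting both exocyclic bonds of the dihydrofuran ring, C2–C1′ (to the guaiacyl ring) and C3–C9. They stand trans on neighbouring carbons, which is what anti addition across the C2=C3 bond of a benzofuran delivers. In one operation a chiral palladium π-allyl complex alkylates C3 of a benzofuran-2-yl borate while the guaiacyl group shifts from boron to C2 on the opposite face, forming both bonds and both stereocentres. The precursor is the lithium borate made in the flask from C2-lithiated 5-chloro-7-methoxybenzofuran and the silyl-protected guaiacyl pinacol boronate. The allyl group is later trimmed to C9–OH, and the C5 chloride carries the Z-enal arm.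

Key step: step 5

Assumption: The H8-BINAP enantiomer that leads to the (2S,3S) boronate 12 is chosen by trial. Compounds 7 and 18 are taken as catalogue materials.

Step 1
Reactants: 1 4-chloro-2-methoxyphenol
Product: 2 4-chloro-2-iodo-6-methoxyphenol
Conditions: I2, NaOH, MeOH/H2O, 0 °C → rt; acidic work-up
Reagents that add atoms: iodine, [I][I]
Why: Electrophilic aromatic iodination of the phenoxide, in which the para position is blocked by chlorine and one ortho position by the methoxy group, so iodine should enter only at the remaining ortho carbon.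

Step 2
Reactants: 2 4-chloro-2-iodo-6-methoxyphenol; 3 ethynyltrimethylsilane
Product: 4 4-chloro-2-methoxy-6-[(trimethylsilyl)ethynyl]phenol
Conditions: PdCl2(PPh3)2 (cat.), CuI (cat.), Et3N, THF, rt
Reagents that add atoms: none
Why: Sonogashira coupling, in which zerovalent palladium inserts into the C–I bond far faster than into the C–Cl bond at room temperature, so the chloride should be kept.

Step 3
Reactants: 4 4-chloro-2-methoxy-6-[(trimethylsilyl)ethynyl]phenol
Product: 6 5-chloro-7-methoxy-1-benzofuran, via 4-chloro-2-ethynyl-6-methoxyphenol 5 (not isolated)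
Conditions: Bu4NF, THF, rt → 65 °C
Reagents that add atoms: none
Why: Fluoride protodesilylation of the alkyne followed by base-mediated 5-endo-dig hydroalkoxylation of the terminal alkyne by the tetrabutylammonium phenoxide, which aromatises to the benzofuran.

Step 4
Reactants: 7 2-methoxy-4-(4,4,5,5-tetramethyl-1,3,2-dioxaborolan-2-yl)phenol
Product: 8 2-[3-methoxy-4-(triisopropylsilyloxy)phenyl]-4,4,5,5-tetramethyl-1,3,2-dioxaborolane
Conditions: TIPSCl, imidazole, DMF, rt
Reagents that add atoms: triisopropylsilyl chloride, CC(C)[Si](Cl)(C(C)C)C(C)C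
Why: Imidazole-mediated O-silylation (silyl ether formation), which removes the acidic phenol proton before the organolithium step and leaves the pinacol boronate untouched.

Step 5
Reactants: 6 5-chloro-7-methoxy-1-benzofuran; 8 2-[3-methoxy-4-(triisopropylsilyloxy)phenyl]-4,4,5,5-tetramethyl-1,3,2-dioxaborolane; 9 allyl acetate
Product: 12 2-{(2S,3S)-3-allyl-5-chloro-7-methoxy-2-[3-methoxy-4-(triisopropylsilyloxy)phenyl]-2,3-dihydro-1-benzofuran-2-yl}-4,4,5,5-tetramethyl-1,3,2-dioxaborolane (aryl trans to allyl; boron cis to allyl), via (5-chloro-7-methoxy-1-benzofuran-2-yl)lithium 10 (not isolated), via lithium aryl(benzofuran-2-yl)(pinacolato)borate 11 (not isolated)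
Conditions: n-BuLi, THF, −78 °C; 8, −78 → 0 °C; then 9, Pd2(dba)3 (cat.), the appropriate enantiomer of H8-BINAP (cat.), THF, 0 °C → rt
Reagents that add atoms: none
Why: Proposed new method: n-BuLi removes the most acidic proton of 6 (C2–H, next to the ring oxygen), aryllithium 10 adds to boronate 8 to give borate 11, and outer-sphere attack of the boron-activated enol-ether carbon C3 on the cationic π-allyl palladium complex of H8-BINAP triggers an anti-periplanar 1,2-shift of the guaiacyl group from boron to C2, which forms C3–C9 and C2–C1′ in one event and dearomatises the furan ring. The closest known reaction type is the palladium-catalysed enantioselective allylation with 1,2-metalate rearrangement of indol-2-yl boronate complexes and allylic acetates; a benzofuran-2-yl borate is a weaker C3 nucleophile and has not been used in this way, hence the label. No ring is closed in this step. C3 is set by the chiral bisphosphine on palladium, which selects the enantiotopic face of the borate that meets the π-allyl unit; C2 is set relative to C3 by the stereoelectronic need for the migrating aryl group to arrive anti to the incoming allyl group, which puts aryl and allyl trans and leaves boron where hydrogen will later stand. The step needs C3-allylation to outrun direct aryl transfer from boron to palladium, lithiation at C2 and not at C6, and an intact C5–Cl bond; the high migratory aptitude of the electron-rich guaiacyl group, the greater acidity of C2–H at −78 °C and the slow oxidative addition of an aryl chloride to a bisphosphine palladium complex at room temperature should secure these.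

Step 6
Reactants: 12 2-{(2S,3S)-3-allyl-5-chloro-7-methoxy-2-[3-methoxy-4-(triisopropylsilyloxy)phenyl]-2,3-dihydro-1-benzofuran-2-yl}-4,4,5,5-tetramethyl-1,3,2-dioxaborolane
Product: 13 4-[(2S,3S)-3-allyl-5-chloro-7-methoxy-2,3-dihydro-1-benzofuran-2-yl]-2-methoxyphenol (trans)
Conditions: Bu4NF·3H2O, THF, rt → 45 °C
Reagents that add atoms: none
Why: Fluoride-mediated protodeboronation of a tertiary benzylic boronic ester, in which the fluoroborate is protonated by water at carbon on the face that boron leaves (retention), so that C2–H should stand where boron stood and the trans relation is kept; the same reagent cleaves the aryl silyl ether.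

Step 7
Reactants: 13 4-[(2S,3S)-3-allyl-5-chloro-7-methoxy-2,3-dihydro-1-benzofuran-2-yl]-2-methoxyphenol
Product: 14 {4-[(2S,3S)-3-allyl-5-chloro-7-methoxy-2,3-dihydro-1-benzofuran-2-yl]-2-methoxyphenoxy}triisopropylsilane
Conditions: TIPSCl, imidazole, DMF, rt
Reagents that add atoms: triisopropylsilyl chloride, CC(C)[Si](Cl)(C(C)C)C(C)C
Why: Silyl ether formation, which caps the electron-rich phenol again before ozonolysis and the carbonate-mediated coupling; the hindered triisopropylsilyl group is chosen for its stability to base.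

Step 8
Reactants: 14 {4-[(2S,3S)-3-allyl-5-chloro-7-methoxy-2,3-dihydro-1-benzofuran-2-yl]-2-methoxyphenoxy}triisopropylsilane
Product: 15 {4-[(2S,3S)-5-chloro-7-methoxy-3-[(1E)-prop-1-en-1-yl]-2,3-dihydro-1-benzofuran-2-yl]-2-methoxyphenoxy}triisopropylsilane
Conditions: [Ir(cod)(PMePh2)2]PF6 (cat., activated with H2, then degassed), THF, rt
Reagents that add atoms: none
Why: Metal hydride alkene isomerisation (hydrometalation and β-hydride elimination), which should move the terminal double bond by one position to the E-propenyl group and stop there, because the new 1,2-disubstituted alkene beside the tertiary C3 inserts slowly; C3 is not touched.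

Step 9
Reactants: 15 {4-[(2S,3S)-5-chloro-7-methoxy-3-[(1E)-prop-1-en-1-yl]-2,3-dihydro-1-benzofuran-2-yl]-2-methoxyphenoxy}triisopropylsilane
Product: 17 {(2S,3R)-5-chloro-7-methoxy-2-[3-methoxy-4-(triisopropylsilyloxy)phenyl]-2,3-dihydro-1-benzofuran-3-yl}methanol, via dihydrobenzofuran-3-carbaldehyde 16 (not isolated)
Conditions: O3, CH2Cl2/MeOH, −78 °C (stopped at alkene consumption); then NaBH4, −78 → 0 °C
Reagents that add atoms: ozone, [O-][O+]=O
Why: Ozonolysis with reductive work-up, in which the alkene reacts far faster than the silylated and chlorinated arenes and aldehyde 16 is reduced in the same flask before its acidic C3–H can epimerise or expel the C2 aryloxy group.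

Step 10
Reactants: 17 {(2S,3R)-5-chloro-7-methoxy-2-[3-methoxy-4-(triisopropylsilyloxy)phenyl]-2,3-dihydro-1-benzofuran-3-yl}methanol; 18 tert-butyldimethyl(prop-2-yn-1-yloxy)silane
Product: 19 {(2S,3R)-5-[3-(tert-butyldimethylsilyloxy)prop-1-yn-1-yl]-7-methoxy-2-[3-methoxy-4-(triisopropylsilyloxy)phenyl]-2,3-dihydro-1-benzofuran-3-yl}methanol
Conditions: PdCl2(MeCN)2 (cat.), XPhos (cat.), Cs2CO3, MeCN, 80 °C
Reagents that add atoms: none
Why: Copper-free Sonogashira coupling of an aryl chloride, in which the bulky electron-rich biarylphosphine lets palladium insert into the electron-rich C5–Cl bond; the silyl cap on the alkynol keeps the later allylic oxygen distinct from the free C9–OH.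

Step 11
Reactants: 20 4-hydroxybenzoic acid
Product: 22 4-(triisopropylsilyloxy)benzoic acid, via triisopropylsilyl 4-(triisopropylsilyloxy)benzoate 21 (not isolated)
Conditions: TIPSCl (2.2 equiv), imidazole, DMF, rt; then K2CO3, MeOH/THF/H2O, rt; citric acid work-up
Reagents that add atoms: triisopropylsilyl chloride, CC(C)[Si](Cl)(C(C)C)C(C)C
Why: Bis-silylation followed by selective hydrolysis of the silyl ester, which is far more labile to mild carbonate than the aryl silyl ether.

Step 12
Reactants: 19 {(2S,3R)-5-[3-(tert-butyldimethylsilyloxy)prop-1-yn-1-yl]-7-methoxy-2-[3-methoxy-4-(triisopropylsilyloxy)phenyl]-2,3-dihydro-1-benzofuran-3-yl}methanol; 22 4-(triisopropylsilyloxy)benzoic acid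
Product: 23 {(2S,3R)-5-[3-(tert-butyldimethylsilyloxy)prop-1-yn-1-yl]-7-methoxy-2-[3-methoxy-4-(triisopropylsilyloxy)phenyl]-2,3-dihydro-1-benzofuran-3-yl}methyl 4-(triisopropylsilyloxy)benzoate
Conditions: DCC, DMAP (cat.), CH2Cl2, 0 °C → rt
Reagents that add atoms: none
Why: Steglich esterification (carbodiimide activation with DMAP acyl transfer) of the only free hydroxyl group, the primary C9–OH.

Step 13
Reactants: 23 {(2S,3R)-5-[3-(tert-butyldimethylsilyloxy)prop-1-yn-1-yl]-7-methoxy-2-[3-methoxy-4-(triisopropylsilyloxy)phenyl]-2,3-dihydro-1-benzofuran-3-yl}methyl 4-(triisopropylsilyloxy)benzoate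
Product: 24 {(2S,3R)-5-(3-hydroxyprop-1-yn-1-yl)-7-methoxy-2-[3-methoxy-4-(triisopropylsilyloxy)phenyl]-2,3-dihydro-1-benzofuran-3-yl}methyl 4-(triisopropylsilyloxy)benzoate
Conditions: p-TsOH·H2O (cat.), MeOH/CH2Cl2, 0 °C
Reagents that add atoms: none
Why: Acid-catalysed methanolysis of a primary alkyl silyl ether, which should be much faster than cleavage of the hindered aryl triisopropylsilyl ethers; at the alkyne stage no stabilised allylic cation can form.

Step 14
Reactants: 24 {(2S,3R)-5-(3-hydroxyprop-1-yn-1-yl)-7-methoxy-2-[3-methoxy-4-(triisopropylsilyloxy)phenyl]-2,3-dihydro-1-benzofuran-3-yl}methyl 4-(triisopropylsilyloxy)benzoate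
Product: 25 {(2S,3R)-5-[(1Z)-3-hydroxyprop-1-en-1-yl]-7-methoxy-2-[3-methoxy-4-(triisopropylsilyloxy)phenyl]-2,3-dihydro-1-benzofuran-3-yl}methyl 4-(triisopropylsilyloxy)benzoate
Conditions: H2 (1 atm), Pd/CaCO3 poisoned with Pb(OAc)2 (Lindlar catalyst), quinoline, EtOAc, rt
Reagents that add atoms: none
Why: Lindlar semihydrogenation, in which syn delivery of one equivalent of hydrogen on the poisoned palladium surface gives the Z-alkene without cleaving the benzylic C2–O bond or reducing the ester.

Step 15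
Reactants: 25 {(2S,3R)-5-[(1Z)-3-hydroxyprop-1-en-1-yl]-7-methoxy-2-[3-methoxy-4-(triisopropylsilyloxy)phenyl]-2,3-dihydro-1-benzofuran-3-yl}methyl 4-(triisopropylsilyloxy)benzoate
Product: 26 {(2S,3R)-7-methoxy-2-[3-methoxy-4-(triisopropylsilyloxy)phenyl]-5-[(1Z)-3-oxoprop-1-en-1-yl]-2,3-dihydro-1-benzofuran-3-yl}methyl 4-(triisopropylsilyloxy)benzoate
Conditions: TEMPO (cat.), PhI(OAc)2, CH2Cl2, rt, in the dark
Reagents that add atoms: none
Why: Oxoammonium-mediated oxidation of a primary allylic alcohol (TEMPO with PhI(OAc)2), a base-free method that should turn the Z-allylic alcohol into the Z-enal without touching the double-bond geometry or over-oxidising.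

Step 16
Reactants: 26 {(2S,3R)-7-methoxy-2-[3-methoxy-4-(triisopropylsilyloxy)phenyl]-5-[(1Z)-3-oxoprop-1-en-1-yl]-2,3-dihydro-1-benzofuran-3-yl}methyl 4-(triisopropylsilyloxy)benzoate
Product: 27 [(2S,3R)-2-(4-hydroxy-3-methoxyphenyl)-7-methoxy-5-[(1Z)-3-oxoprop-1-en-1-yl]-2,3-dihydro-1-benzofuran-3-yl]methyl 4-hydroxybenzoate
Conditions: Bu4NF, AcOH (1:1), THF, 0 °C
Reagents that add atoms: none
Why: Fluoride cleavage of both aryl silyl ethers, with acetic acid buffering the phenoxides so that neither the Z-enal nor the benzoate ester should meet a strong base.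

Compound list
1 | 4-chloro-2-methoxyphenol | COc1cc(Cl)ccc1O | starting material
2 | 4-chloro-2-iodo-6-methoxyphenol | COc1cc(Cl)cc(I)c1O | intermediate
3 | ethynyltrimethylsilane | C#C[Si](C)(C)C | starting material
4 | 4-chloro-2-methoxy-6-[(trimethylsilyl)ethynyl]phenol | COc1cc(Cl)cc(C#C[Si](C)(C)C)c1O | intermediate
5 | 4-chloro-2-ethynyl-6-methoxyphenol | COc1cc(Cl)cc(C#C)c1O | intermediate
6 | 5-chloro-7-methoxy-1-benzofuran | COc1cc(Cl)cc2ccoc12 | intermediate
7 | 2-methoxy-4-(4,4,5,5-tetramethyl-1,3,2-dioxaborolan-2-yl)phenol | COc1cc(B2OC(C)(C)C(C)(C)O2)ccc1O | starting material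
8 | 2-[3-methoxy-4-(triisopropylsilyloxy)phenyl]-4,4,5,5-tetramethyl-1,3,2-dioxaborolane | COc1cc(B2OC(C)(C)C(C)(C)O2)ccc1O[Si](C(C)C)(C(C)C)C(C)C | intermediate
9 | allyl acetate | C=CCOC(C)=O | starting material
10 | (5-chloro-7-methoxy-1-benzofuran-2-yl)lithium | COc1cc(Cl)cc2cc([Li])oc12 | intermediate
11 | lithium (5-chloro-7-methoxy-1-benzofuran-2-yl)[3-methoxy-4-(triisopropylsilyloxy)phenyl](pinacolato)borate | [Li+].COc1cc(Cl)cc2cc(oc12)[B-]1(OC(C)(C)C(C)(C)O1)c1ccc(O[Si](C(C)C)(C(C)C)C(C)C)c(OC)c1 | intermediate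
12 | 2-{(2S,3S)-3-allyl-5-chloro-7-methoxy-2-[3-methoxy-4-(triisopropylsilyloxy)phenyl]-2,3-dihydro-1-benzofuran-2-yl}-4,4,5,5-tetramethyl-1,3,2-dioxaborolane (aryl trans to allyl) | COc1cc([C@@]2(B4OC(C)(C)C(C)(C)O4)Oc3c(OC)cc(Cl)cc3[C@@H]2CC=C)ccc1O[Si](C(C)C)(C(C)C)C(C)C | intermediate
13 | 4-[(2S,3S)-3-allyl-5-chloro-7-methoxy-2,3-dihydro-1-benzofuran-2-yl]-2-methoxyphenol | COc1cc([C@H]2Oc3c(OC)cc(Cl)cc3[C@@H]2CC=C)ccc1O | intermediate
14 | {4-[(2S,3S)-3-allyl-5-chloro-7-methoxy-2,3-dihydro-1-benzofuran-2-yl]-2-methoxyphenoxy}triisopropylsilane | COc1cc([C@H]2Oc3c(OC)cc(Cl)cc3[C@@H]2CC=C)ccc1O[Si](C(C)C)(C(C)C)C(C)C | intermediate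
15 | {4-[(2S,3S)-5-chloro-7-methoxy-3-[(1E)-prop-1-en-1-yl]-2,3-dihydro-1-benzofuran-2-yl]-2-methoxyphenoxy}triisopropylsilane | COc1cc([C@H]2Oc3c(OC)cc(Cl)cc3[C@@H]2/C=C/C)ccc1O[Si](C(C)C)(C(C)C)C(C)C | intermediate
16 | (2S,3S)-5-chloro-7-methoxy-2-[3-methoxy-4-(triisopropylsilyloxy)phenyl]-2,3-dihydro-1-benzofuran-3-carbaldehyde | COc1cc([C@H]2Oc3c(OC)cc(Cl)cc3[C@@H]2C=O)ccc1O[Si](C(C)C)(C(C)C)C(C)C | intermediate
17 | {(2S,3R)-5-chloro-7-methoxy-2-[3-methoxy-4-(triisopropylsilyloxy)phenyl]-2,3-dihydro-1-benzofuran-3-yl}methanol | COc1cc([C@H]2Oc3c(OC)cc(Cl)cc3[C@@H]2CO)ccc1O[Si](C(C)C)(C(C)C)C(C)C | intermediate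
18 | tert-butyldimethyl(prop-2-yn-1-yloxy)silane | C#CCO[Si](C)(C)C(C)(C)C | starting material
19 | {(2S,3R)-5-[3-(tert-butyldimethylsilyloxy)prop-1-yn-1-yl]-7-methoxy-2-[3-methoxy-4-(triisopropylsilyloxy)phenyl]-2,3-dihydro-1-benzofuran-3-yl}methanol | COc1cc([C@H]2Oc3c(OC)cc(C#CCO[Si](C)(C)C(C)(C)C)cc3[C@@H]2CO)ccc1O[Si](C(C)C)(C(C)C)C(C)C | intermediate
20 | 4-hydroxybenzoic acid | OC(=O)c1ccc(O)cc1 | starting material
21 | triisopropylsilyl 4-(triisopropylsilyloxy)benzoate | CC(C)[Si](OC(=O)c1ccc(O[Si](C(C)C)(C(C)C)C(C)C)cc1)(C(C)C)C(C)C | intermediate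
22 | 4-(triisopropylsilyloxy)benzoic acid | OC(=O)c1ccc(O[Si](C(C)C)(C(C)C)C(C)C)cc1 | intermediate
23 | {(2S,3R)-5-[3-(tert-butyldimethylsilyloxy)prop-1-yn-1-yl]-7-methoxy-2-[3-methoxy-4-(triisopropylsilyloxy)phenyl]-2,3-dihydro-1-benzofuran-3-yl}methyl 4-(triisopropylsilyloxy)benzoate | COc1cc([C@H]2Oc3c(OC)cc(C#CCO[Si](C)(C)C(C)(C)C)cc3[C@@H]2COC(=O)c2ccc(O[Si](C(C)C)(C(C)C)C(C)C)cc2)ccc1O[Si](C(C)C)(C(C)C)C(C)C | intermediate
24 | {(2S,3R)-5-(3-hydroxyprop-1-yn-1-yl)-7-methoxy-2-[3-methoxy-4-(triisopropylsilyloxy)phenyl]-2,3-dihydro-1-benzofuran-3-yl}methyl 4-(triisopropylsilyloxy)benzoate | COc1cc([C@H]2Oc3c(OC)cc(C#CCO)cc3[C@@H]2COC(=O)c2ccc(O[Si](C(C)C)(C(C)C)C(C)C)cc2)ccc1O[Si](C(C)C)(C(C)C)C(C)C | intermediate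
25 | {(2S,3R)-5-[(1Z)-3-hydroxyprop-1-en-1-yl]-7-methoxy-2-[3-methoxy-4-(triisopropylsilyloxy)phenyl]-2,3-dihydro-1-benzofuran-3-yl}methyl 4-(triisopropylsilyloxy)benzoate | COc1cc([C@H]2Oc3c(OC)cc(/C=C\CO)cc3[C@@H]2COC(=O)c2ccc(O[Si](C(C)C)(C(C)C)C(C)C)cc2)ccc1O[Si](C(C)C)(C(C)C)C(C)C | intermediate
26 | {(2S,3R)-7-methoxy-2-[3-methoxy-4-(triisopropylsilyloxy)phenyl]-5-[(1Z)-3-oxoprop-1-en-1-yl]-2,3-dihydro-1-benzofuran-3-yl}methyl 4-(triisopropylsilyloxy)benzoate | COc1cc([C@H]2Oc3c(OC)cc(/C=C\C=O)cc3[C@@H]2COC(=O)c2ccc(O[Si](C(C)C)(C(C)C)C(C)C)cc2)ccc1O[Si](C(C)C)(C(C)C)C(C)C | intermediate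
27 | [(2S,3R)-2-(4-hydroxy-3-methoxyphenyl)-7-methoxy-5-[(1Z)-3-oxoprop-1-en-1-yl]-2,3-dihydro-1-benzofuran-3-yl]methyl 4-hydroxybenzoate | COc1cc([C@H]2Oc3c(OC)cc(/C=C\C=O)cc3[C@@H]2COC(=O)c2ccc(O)cc2)ccc1O | target

Total step count: 16 steps.
Longest linear sequence: 14 steps (steps 1–3, 5–10 and 12–16, from 4-chloro-2-methoxyphenol); steps 4 and 11 are side branches.

Steps most likely to fail

Step 5 (the new method). C3 of the benzofuranyl borate may attack the π-allyl complex too slowly, so that direct aryl transfer from boron to palladium and plain allyl–aryl coupling take over, or the ligand may discriminate the two faces of the borate poorly. The fallback uses known chemistry and closes the dihydrofuran ring through the C2–C3 bond instead; it sets out from 2 and comes back to the route at 17. Vanillin is silylated (TIPSCl, imidazole) to 3-methoxy-4-(triisopropylsilyloxy)benzaldehyde F1 and reduced (NaBH4) to [3-methoxy-4-(triisopropylsilyloxy)phenyl]methanol F2. Mitsunobu etherification of 2 with this alcohol (PPh3, DIAD) should give the benzyl aryl ether {4-[(4-chloro-2-iodo-6-methoxyphenoxy)methyl]-2-methoxyphenoxy}triisopropylsilane F3. Palladium-catalysed coupling of the aryl iodide with methyl diazoacetate (Pd(PPh3)4, Ag2CO3, Et3N, toluene, rt) should give methyl 2-(5-chloro-3-methoxy-2-{[3-methoxy-4-(triisopropylsilyloxy)benzyl]oxy}phenyl)-2-diazoacetate F4. Enantioselective intramolecular rhodium carbenoid insertion into the benzylic C–H bond (Rh2(S-PTTL)4 or its mirror image, whichever gives 2S; toluene, −60 °C) should give the cis ester methyl (2S,3R)-5-chloro-7-methoxy-2-[3-methoxy-4-(triisopropylsilyloxy)phenyl]-2,3-dihydro-1-benzofuran-3-carboxylate F5. DBU should epimerise C3 to the trans ester methyl (2S,3S)-5-chloro-7-methoxy-2-[3-methoxy-4-(triisopropylsilyloxy)phenyl]-2,3-dihydro-1-benzofuran-3-carboxylate F6, and LiBH4 reduction of the ester then gives 17.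

Step 6. Stereochemical fidelity at C2 may be lost, either by protonation from both faces or by reversible opening of the C2–O1 bond through the para-phenoxide once the silyl group has gone. The fallback gives up stereoretention and relies on thermodynamic control by the untouched C3 centre; it sets out from 12 and comes back at 13. Fluoride protodeboronation is run without regard to fidelity, which would give 13 mixed with its cis epimer 4-[(2R,3S)-3-allyl-5-chloro-7-methoxy-2,3-dihydro-1-benzofuran-2-yl]-2-methoxyphenol F7. The mixture is then stirred with catalytic CF3CO2H in CH2Cl2, where reversible ionisation of the C2–O1 bond through the para-quinone methide should converge both epimers on the more stable trans compound 13.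

Step 10. At the temperature that the electron-rich C–Cl bond demands, the alkyne may be consumed by oligomerisation and the carbonate base may begin to strip the aryl silyl ether. The fallback separates C–Cl activation from the alkyne coupling by a halogen exchange through boron; it sets out from 17 and comes back at 19. Miyaura borylation of the chloride with an acetate base (B2pin2, Pd2(dba)3, XPhos, KOAc, dioxane, 100 °C) should give {(2S,3R)-7-methoxy-2-[3-methoxy-4-(triisopropylsilyloxy)phenyl]-5-(4,4,5,5-tetramethyl-1,3,2-dioxaborolan-2-yl)-2,3-dihydro-1-benzofuran-3-yl}methanol F8. Copper-catalysed iododeboronation (CuI, 1,10-phenanthroline, KI, MeOH/H2O, air) should give {(2S,3R)-5-iodo-7-methoxy-2-[3-methoxy-4-(triisopropylsilyloxy)phenyl]-2,3-dihydro-1-benzofuran-3-yl}methanol F9. A room-temperature Sonogashira coupling with 18 (PdCl2(PPh3)2, CuI, Et3N) then gives 19.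

Further compounds
F1 | step 5 | 3-methoxy-4-(triisopropylsilyloxy)benzaldehyde | COc1cc(C=O)ccc1O[Si](C(C)C)(C(C)C)C(C)C
F2 | step 5 | [3-methoxy-4-(triisopropylsilyloxy)phenyl]methanol | COc1cc(CO)ccc1O[Si](C(C)C)(C(C)C)C(C)C
F3 | step 5 | {4-[(4-chloro-2-iodo-6-methoxyphenoxy)methyl]-2-methoxyphenoxy}triisopropylsilane | COc1cc(COc2c(I)cc(Cl)cc2OC)ccc1O[Si](C(C)C)(C(C)C)C(C)C
F4 | step 5 | methyl 2-(5-chloro-3-methoxy-2-{[3-methoxy-4-(triisopropylsilyloxy)benzyl]oxy}phenyl)-2-diazoacetate | COC(=O)C(=[N+]=[N-])c1cc(Cl)cc(OC)c1OCc1ccc(O[Si](C(C)C)(C(C)C)C(C)C)c(OC)c1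
F5 | step 5 | methyl (2S,3R)-5-chloro-7-methoxy-2-[3-methoxy-4-(triisopropylsilyloxy)phenyl]-2,3-dihydro-1-benzofuran-3-carboxylate (cis) | COc1cc([C@H]2Oc3c(OC)cc(Cl)cc3[C@H]2C(=O)OC)ccc1O[Si](C(C)C)(C(C)C)C(C)C
F6 | step 5 | methyl (2S,3S)-5-chloro-7-methoxy-2-[3-methoxy-4-(triisopropylsilyloxy)phenyl]-2,3-dihydro-1-benzofuran-3-carboxylate (trans) | COc1cc([C@H]2Oc3c(OC)cc(Cl)cc3[C@@H]2C(=O)OC)ccc1O[Si](C(C)C)(C(C)C)C(C)C
F7 | step 6 | 4-[(2R,3S)-3-allyl-5-chloro-7-methoxy-2,3-dihydro-1-benzofuran-2-yl]-2-methoxyphenol (cis) | COc1cc([C@@H]2Oc3c(OC)cc(Cl)cc3[C@@H]2CC=C)ccc1O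
F8 | step 10 | {(2S,3R)-7-methoxy-2-[3-methoxy-4-(triisopropylsilyloxy)phenyl]-5-(4,4,5,5-tetramethyl-1,3,2-dioxaborolan-2-yl)-2,3-dihydro-1-benzofuran-3-yl}methanol | COc1cc([C@H]2Oc3c(OC)cc(B4OC(C)(C)C(C)(C)O4)cc3[C@@H]2CO)ccc1O[Si](C(C)C)(C(C)C)C(C)C
F9 | step 10 | {(2S,3R)-5-iodo-7-methoxy-2-[3-methoxy-4-(triisopropylsilyloxy)phenyl]-2,3-dihydro-1-benzofuran-3-yl}methanol | COc1cc([C@H]2Oc3c(OC)cc(I)cc3[C@@H]2CO)ccc1O[Si](C(C)C)(C(C)C)C(C)C
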